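**Retrosynthetic overview**
1. The target is (2R)-1,1-bis(2,4,5-trimethoxyphenyl)propan-2-ol. C2 is the only stereocentre, because C1 carries two identical aryl groups.
2. Last disconnection, C1–Ar: dehydrative Friedel–Crafts reaction of 1,2,4-trimethoxybenzene at the benzylic carbinol of (2R)-1-(2,4,5-trimethoxyphenyl)propane-1,2-diol. The C1 configuration of that diol does not matter.
3. Key disconnection, C1–C2: an aroyl anion (the thiamine diphosphate Breslow enaminol of 2,4,5-trimethoxybenzaldehyde) adds to acetaldehyde in an enzyme-catalysed asymmetric cross-benzoin. Two carbonyl carbons are joined and C2 is set as R in the same bond-forming event. The ketone is reduced in the same pot.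
4. No ring is formed. Both benzene rings are bought intact.

Assumption: the SMILES descriptor reads as R at C2 (OH > CHAr2 > CH3 > H), and recombinant benzaldehyde lyase (BAL) counts as an obtainable catalyst, not as a starting material.

**Step 1**
Reactants: 1 2,4,5-trimethoxybenzaldehyde (asaraldehyde); 2 acetaldehyde
Product: 5 (2R)-1-(2,4,5-trimethoxyphenyl)propane-1,2-diol (C1 epimer mixture), via Breslow enaminol 3 (not isolated), via acyloin 4 (not isolated)
Conditions: 1 (20 mM), 2 (5 equiv, in portions), BAL (benzaldehyde lyase, Pseudomonas fluorescens, recombinant), thiamine diphosphate (0.25 mM), MgSO4 (2.5 mM), K2HPO4/KH2PO4 buffer (50 mM, pH 8.0)/DMSO 4:1, 30 °C, 24 h; then NaBH4 (4 equiv, solid, in portions), 0 °C, 1 h, same pot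
Reagents that add atoms: none
Why: This is a thiamine-diphosphate-dependent asymmetric cross-benzoin (enzymatic carboligation) followed by borohydride reduction in the same pot, in which the cofactor ylide adds to 1 and tautomerises to Breslow enaminol 3, an aroyl anion equivalent that reverses the polarity of the aldehyde carbon and attacks the Si face of the equally electrophilic carbonyl carbon of 2 to set C2 as R (the sense BAL shows for (R)-2-hydroxypropiophenones, typically >98% ee), after which NaBH4 at once converts the base-sensitive acyloin 4 into the configurationally stable diol 5, whose new C1 centre is left uncontrolled because step 2 erases it.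

**Step 2**
Reactants: 5 (2R)-1-(2,4,5-trimethoxyphenyl)propane-1,2-diol; 6 1,2,4-trimethoxybenzene
Product: 8 (2R)-1,1-bis(2,4,5-trimethoxyphenyl)propan-2-ol, via benzylic cation 7 (not isolated)
Conditions: 6 (3 equiv), p-TsOH·H2O (5 mol %), HFIP (0.1 M), 0 °C to rt, 2 h
Reagents that add atoms: none
Why: In this Brønsted-acid-catalysed dehydrative Friedel–Crafts benzylation in HFIP only the benzylic C1–OH, which has ortho- and para-methoxy donors, ionises to cation 7, and 6 captures it at its most nucleophilic position C5 (para to the 2-OMe, ortho to the 4-OMe) to build the second 2,4,5-trimethoxyphenyl group, so C1 stops being stereogenic while the C2–O and C2–H bonds are never touched and the R configuration is kept.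

**Compound list**
1 | 2,4,5-trimethoxybenzaldehyde (asaraldehyde) | COc1cc(OC)c(C=O)cc1OC | starting material
2 | acetaldehyde | CC=O | starting material
3 | Breslow enaminol of 1 on thiamine diphosphate (enzyme-bound aroyl anion equivalent) | Cc1ncc(CN2C(C)=C(CCOP(=O)(O)OP(=O)(O)O)SC2=C(O)c2cc(OC)c(OC)cc2OC)c(N)n1 | intermediate
4 | (2R)-2-hydroxy-1-(2,4,5-trimethoxyphenyl)propan-1-one | C[C@@H](O)C(=O)c1cc(OC)c(OC)cc1OC | intermediate
5 | (2R)-1-(2,4,5-trimethoxyphenyl)propane-1,2-diol, C1 epimer mixture | C[C@@H](O)C(O)c1cc(OC)c(OC)cc1OC | intermediate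
6 | 1,2,4-trimethoxybenzene | COc1ccc(OC)c(OC)c1 | starting material
7 | (2R)-2-hydroxy-1-(2,4,5-trimethoxyphenyl)propan-1-ylium (benzylic cation) | C[C@@H](O)[CH+]c1cc(OC)c(OC)cc1OC | intermediate
8 | (2R)-1,1-bis(2,4,5-trimethoxyphenyl)propan-2-ol | COc1cc(OC)c(C(c2cc(OC)c(OC)cc2OC)[C@@H](C)O)cc1OC | target

**Total step count:** 2 (two isolations covering three transformations). **Longest linear sequence:** 2.

**Steps most likely to fail**
The route has only two steps, so the two stages of step 1 are ranked separately.

1. **Step 1, carboligation stage.** Aldehyde 1 is ortho-substituted, very electron-rich and poorly water-soluble. It may be a slow donor for BAL, or it may stall at its own benzoin.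
   - The fallback sets out from 1 and comes back at 4.
   - Aldehyde 1 is condensed with propane-1,3-dithiol (BF3·OEt2, CH2Cl2, 0 °C) to 2-(2,4,5-trimethoxyphenyl)-1,3-dithiane F1.
   - n-BuLi (THF, −30 °C) turns F1 into 2-lithio-2-(2,4,5-trimethoxyphenyl)-1,3-dithiane F2, a stoichiometric aroyl anion equivalent.
   - F2 is acetylated with N-methoxy-N-methylacetamide (−78 °C, aqueous NH4Cl quench) to 1-[2-(2,4,5-trimethoxyphenyl)-1,3-dithian-2-yl]ethan-1-one F3.
   - Reduction with BH3·SMe2 and (S)-2-methyl-CBS-oxazaborolidine (10 mol %, THF, −20 °C) gives (1R)-1-[2-(2,4,5-trimethoxyphenyl)-1,3-dithian-2-yl]ethan-1-ol F4. Here the quaternary dithianyl carbon is the large group and methyl the small one.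
   - Non-oxidative unmasking (MeI, CaCO3, MeCN/H2O, 40 °C) returns 4; oxidants are avoided because of the electron-rich ring. Ketone 4 is then reduced with NaBH4 in MeOH at 0 °C to 5.

2. **Step 2.** Cation 7 can collapse by hydride shift or by loss of the C2 proton to the achiral aryl acetone before 6 traps it. Too much acid could also trigger aryl migration in 8.
   - The fallback sets out from 5 and comes back at 8.
   - Diol 5 is peracetylated (Ac2O, pyridine, 4-(dimethylamino)pyridine, CH2Cl2) to (2R)-1-(2,4,5-trimethoxyphenyl)propane-1,2-diyl diacetate F5.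
   - With Bi(OTf)3 (5 mol %) and 6 (3 equiv) in CH2Cl2 at −20 °C only the benzylic acetate leaves. The C2 acetate assists by neighbouring-group participation, and as an ester oxygen it no longer drives hydride shift or enol formation.
   - Arylation therefore gives (2R)-1,1-bis(2,4,5-trimethoxyphenyl)propan-2-yl acetate F6.
   - K2CO3 in MeOH at rt cleaves the acetate to 8.

3. **Step 1, borohydride stage.** NaBH4 hydrolyses quickly in the buffer. The pH rise it causes can also racemise or tautomerise 4 before it is reduced.
   - The fallback sets out from 4 and comes back at 8.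
   - Ketone 4 is extracted from the enzyme mixture (EtOAc, pH 7) and isolated.
   - 1-Bromo-2,4,5-trimethoxybenzene and n-BuLi (THF, −78 °C) give 2,4,5-trimethoxyphenyllithium F7.
   - F7 (2.2 equiv) adds to the ketone of 4 (aqueous NH4Cl quench) to give (2R)-1,1-bis(2,4,5-trimethoxyphenyl)propane-1,2-diol F8. The first equivalent is spent on the OH group.
   - Ionic hydrogenation (Et3SiH, 5 equiv, present before CF3CO2H is added, CH2Cl2, −20 °C) removes only the tertiary, doubly benzylic OH and delivers 8. This bypasses both the hydride addition to 4 and step 2.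

**Further compounds**
F1 | step 1 | 2-(2,4,5-trimethoxyphenyl)-1,3-dithiane | COc1cc(OC)c(C2SCCCS2)cc1OC
F2 | step 1 | 2-lithio-2-(2,4,5-trimethoxyphenyl)-1,3-dithiane | [Li]C1(SCCCS1)c1cc(OC)c(OC)cc1OC
F3 | step 1 | 1-[2-(2,4,5-trimethoxyphenyl)-1,3-dithian-2-yl]ethan-1-one | CC(=O)C1(SCCCS1)c1cc(OC)c(OC)cc1OC
F4 | step 1 | (1R)-1-[2-(2,4,5-trimethoxyphenyl)-1,3-dithian-2-yl]ethan-1-ol | C[C@@H](O)C1(SCCCS1)c1cc(OC)c(OC)cc1OC
F5 | step 2 | (2R)-1-(2,4,5-trimethoxyphenyl)propane-1,2-diyl diacetate, C1 epimer mixture | C[C@@H](OC(C)=O)C(OC(C)=O)c1cc(OC)c(OC)cc1OC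
F6 | step 2 | (2R)-1,1-bis(2,4,5-trimethoxyphenyl)propan-2-yl acetate | COc1cc(OC)c(C(c2cc(OC)c(OC)cc2OC)[C@@H](C)OC(C)=O)cc1OC
F7 | step 1 | 2,4,5-trimethoxyphenyllithium | [Li]c1cc(OC)c(OC)cc1OC
F8 | step 1 | (2R)-1,1-bis(2,4,5-trimethoxyphenyl)propane-1,2-diol | C[C@@H](O)C(O)(c1cc(OC)c(OC)cc1OC)c1cc(OC)c(OC)cc1OC
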